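## Retrosynthetic overview

1. The C10' alcohol comes from an ester; the C10–C11 bond comes from a palladium coupling of a (Z)-alkenylsilane core with an all-E iodo-pentaenoate, itself made from a symmetric C10 dialdehyde (mono-olefination, then iodo-olefination).
2. In the core, the C3 alcohol comes from a ketone, the C6=C7 alkene from dehydration of a tertiary carbinol, and the gem-dimethyl group from conjugate methylation of an enone.
3. Key step: a 4-alkyl-3,5-dimethylphenol is oxidatively dearomatized to a symmetric p-quinol, and the C8 carbinol then closes by 5-exo oxa-Michael addition onto one of the two equivalent enones, which sets C5.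
4. The phenol side chain is a (Z)-vinylsilane, made by copper-catalysed anti-carbomagnesiation of an (S)-propargylic alcohol; that alcohol comes from asymmetric transfer hydrogenation of an ynone built on 4-bromo-3,5-dimethylphenol.
5. Ring order: the carbocycle is the original benzene ring; the oxygen ring is closed second, onto the dearomatized ring.

Assumption: the SMILES is read as (3S,5R,8S) with the C9=C10 bond Z (C8 and C11 cis, methyl trans to C11) and all other double bonds E; comments use carotenoid numbering (C1 = CMe2, C3 = CHOH, C5 = C(CH3)–O, C6=C7 = ring alkene, C8 = O–CH, C9 = C–CH3).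

## Route

Step 1
Reactants: 1 4-bromo-3,5-dimethylphenol; 2 2-bromo-N-methoxy-N-methylacetamide
Product: 4 2-(4-hydroxy-2,6-dimethylphenyl)-N-methoxy-N-methylacetamide, via zinc enolate 3 (not isolated)
Conditions: Zn dust, THF, rt (2 gives 3, 2.5 equiv); then 1, Pd(dba)2 (2 mol %), P(t-Bu)3 (4 mol %), THF, 60 °C
Reagents that add atoms: none
Why: Palladium-catalysed α-arylation of a zinc amide enolate (Reformatsky–Negishi type) tolerates the hindered, electron-rich bromide, with one extra equivalent of 3 spent on the phenol O–H, and the Weinreb amide prepares a clean ketone synthesis.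

Step 2
Reactants: 4 2-(4-hydroxy-2,6-dimethylphenyl)-N-methoxy-N-methylacetamide
Product: 5 1-(4-hydroxy-2,6-dimethylphenyl)-4-(trimethylsilyl)but-3-yn-2-one
Conditions: LiC≡CSiMe3 (2.5 equiv), THF, −78 → 0 °C; aq NH4Cl
Reagents that add atoms: lithium (trimethylsilyl)acetylide, [Li+].[C-]#C[Si](C)(C)C
Why: Weinreb ketone synthesis, in which the chelated tetrahedral intermediate stops the addition at the ynone and the phenoxide formed by the first equivalent is inert.

Step 3
Reactants: 5 1-(4-hydroxy-2,6-dimethylphenyl)-4-(trimethylsilyl)but-3-yn-2-one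
Product: 7 4-[(2S)-2-hydroxybut-3-yn-1-yl]-3,5-dimethylphenol, via silyl alkynol 6 (not isolated)
Conditions: RuCl[(S,S)-TsDPEN](p-cymene) (1 mol %), i-PrOH, rt; evaporate; K2CO3 (cat.), MeOH, rt
Reagents that add atoms: none
Why: Noyori asymmetric transfer hydrogenation of an alkynyl ketone, where the alkyne takes the place of the aryl group in the usual model so that the (S,S)-catalyst gives the (S)-carbinol (future C8) in high ee, followed by methanolysis of the alkynylsilane.

Step 4
Reactants: 7 4-[(2S)-2-hydroxybut-3-yn-1-yl]-3,5-dimethylphenol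
Product: 9 4-[(2S,3Z)-4-[benzyl(dimethyl)silyl]-2-hydroxy-3-methylbut-3-en-1-yl]-3,5-dimethylphenol, via vinylmagnesium chelate 8 (not isolated)
Conditions: MeMgBr (4 equiv), CuI (10 mol %), THF, 0 °C → rt; BnMe2SiCl (3 equiv), 40 °C; K2CO3, MeOH (cleaves O–Si)
Reagents that add atoms: methylmagnesium bromide, C[Mg]Br; benzyl(chloro)dimethylsilane, C[Si](C)(Cl)Cc1ccccc1
Why: Copper-catalysed anti-carbomagnesiation of a propargylic alkoxide (Duboudin–Jousseaume reaction) puts the methyl on C9 and magnesium on C10 cis to the carbinol carbon in a five-membered chelate, and silylation with retention fixes the Z geometry without touching the C8 stereocentre.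

Step 5
Reactants: 9 4-[(2S,3Z)-4-[benzyl(dimethyl)silyl]-2-hydroxy-3-methylbut-3-en-1-yl]-3,5-dimethylphenol
Product: 11 (2S,3aR,7aR)-2-[(1Z)-1-[benzyl(dimethyl)silyl]prop-1-en-2-yl]-3a-hydroxy-4,7a-dimethyl-3,3a,7,7a-tetrahydro-1-benzofuran-6(2H)-one, via quinol 10 (not isolated)
Conditions: PhI(OAc)2 (1.1 equiv), MeCN/H2O (4:1), 0 °C; extract; DBU (0.2 equiv), CH2Cl2, rt
Reagents that add atoms: water, O
Why: Proposed new method: trivalent-iodine oxidation of the phenol with para capture of water (known p-quinol formation) gives a symmetric cross-conjugated dienone whose two enones are diastereotopic, and reversible base-catalysed 5-exo-trig oxa-Michael addition of the (S)-C8 hydroxyl to a methyl-bearing β-carbon must give a cis-fused ring and, under thermodynamic control, should place the bulky C8 substituent on the convex face next to the angular CH3 and OH instead of under the carbocycle, which sets C5 (7aR) and the temporary C6 centre (3aR) from C8; the closest known reactions are the tyrosol-quinol to rengyolone cyclisation and acid-catalysed desymmetrising oxa-Michael reactions of cyclohexadienones, the new elements being the fully substituted ether carbon and the remote substrate control, and the minor diastereomer can be re-equilibrated through 10.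

Step 6
Reactants: 11 (2S,3aR,7aR)-2-[(1Z)-1-[benzyl(dimethyl)silyl]prop-1-en-2-yl]-3a-hydroxy-4,7a-dimethyl-3,3a,7,7a-tetrahydro-1-benzofuran-6(2H)-one
Product: 12 (2S,3aR,7aR)-2-[(1Z)-1-[benzyl(dimethyl)silyl]prop-1-en-2-yl]-3a-hydroxy-4,4,7a-trimethylhexahydro-1-benzofuran-6(2H)-one
Conditions: Me2CuLi (from MeLi, CuI; 4 equiv), Me3SiCl (5 equiv), THF/Et2O, −78 → −20 °C; aq citric acid, MeOH, 0 °C
Reagents that add atoms: lithium dimethylcuprate, [Li+].C[Cu-]C
Why: Chlorosilane-accelerated Gilman conjugate addition to the remaining β-methyl enone creates the gem-dimethyl carbon (no new stereocentre) under non-basic conditions that keep the β-alkoxy ketone closed and leave the vinylsilane untouched.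

Step 7
Reactants: 12 (2S,3aR,7aR)-2-[(1Z)-1-[benzyl(dimethyl)silyl]prop-1-en-2-yl]-3a-hydroxy-4,4,7a-trimethylhexahydro-1-benzofuran-6(2H)-one
Product: 13 (2S,7aR)-2-[(1Z)-1-[benzyl(dimethyl)silyl]prop-1-en-2-yl]-4,4,7a-trimethyl-2,4,5,7a-tetrahydro-1-benzofuran-6(7H)-one
Conditions: SOCl2 (1.5 equiv), pyridine, CH2Cl2, −20 → 0 °C; used crude
Reagents that add atoms: none
Why: Dehydration of the tertiary alcohol through its chlorosulfite by pyridine-induced E2 elimination can only go towards C7 because C1 and C5 carry no hydrogen, and the β-oxygen disfavours ionisation at C6 and skeletal shifts, so the temporary C6 centre is erased as planned.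

Step 8
Reactants: 13 (2S,7aR)-2-[(1Z)-1-[benzyl(dimethyl)silyl]prop-1-en-2-yl]-4,4,7a-trimethyl-2,4,5,7a-tetrahydro-1-benzofuran-6(7H)-one
Product: 14 (2S,6S,7aR)-2-[(1Z)-1-[benzyl(dimethyl)silyl]prop-1-en-2-yl]-4,4,7a-trimethyl-2,4,5,6,7,7a-hexahydro-1-benzofuran-6-ol
Conditions: LiBH(s-Bu)3 (1.3 equiv), THF, −78 °C; H2O
Reagents that add atoms: none
Why: Bulky-hydride ketone reduction, in which the two syn-axial methyl groups on C1 and C5 block axial attack so that equatorial delivery gives the axial (3S) alcohol cis to the C5 methyl.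

Step 9
Reactants: 15 (2E,4E,6E)-2,7-dimethylocta-2,4,6-trienedial; 16 triethyl phosphonoacetate
Product: 17 ethyl (2E,4E,6E,8E)-4,9-dimethyl-10-oxodeca-2,4,6,8-tetraenoate
Conditions: NaH, THF, 0 °C; anion of 16 added slowly to 15 (2 equiv, excess recovered)
Reagents that add atoms: none
Why: Horner–Wadsworth–Emmons mono-olefination breaks the symmetry of the dialdehyde and gives the E-enoate.

Step 10
Reactants: 17 ethyl (2E,4E,6E,8E)-4,9-dimethyl-10-oxodeca-2,4,6,8-tetraenoate; 18 iodoform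
Product: 19 ethyl (2E,4E,6E,8E,10E)-11-iodo-4,9-dimethylundeca-2,4,6,8,10-pentaenoate
Conditions: CrCl2 (6 equiv), THF/dioxane (1:6), 0 °C → rt, dark
Reagents that add atoms: none
Why: Takai iodo-olefination of the enal with the gem-dichromium species from iodoform gives the (E)-vinyl iodide.

Step 11
Reactants: 14 (2S,6S,7aR)-2-[(1Z)-1-[benzyl(dimethyl)silyl]prop-1-en-2-yl]-4,4,7a-trimethyl-2,4,5,6,7,7a-hexahydro-1-benzofuran-6-ol; 19 ethyl (2E,4E,6E,8E,10E)-11-iodo-4,9-dimethylundeca-2,4,6,8,10-pentaenoate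
Product: 21 ethyl (2E,4E,6E,8E,10E,12Z)-13-[(2S,6S,7aR)-6-hydroxy-4,4,7a-trimethyl-2,4,5,6,7,7a-hexahydro-1-benzofuran-2-yl]-4,9-dimethyltetradeca-2,4,6,8,10,12-hexaenoate, via silanol 20 (not isolated)
Conditions: Bu4NF (2.5 equiv), THF, 0 °C → rt; then 19, Pd2(dba)3·CHCl3 (2.5 mol %), rt, dark
Reagents that add atoms: none
Why: Fluoride-promoted Hiyama–Denmark cross-coupling, in which fluoride cleaves the benzyl–silicon bond to the silanol that transmetalates to the polyenyl–palladium iodide and couples with retention at both sp2 carbons, gives the 9Z,11E-diene without acid or strong base.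

Step 12
Reactants: 21 ethyl (2E,4E,6E,8E,10E,12Z)-13-[(2S,6S,7aR)-6-hydroxy-4,4,7a-trimethyl-2,4,5,6,7,7a-hexahydro-1-benzofuran-2-yl]-4,9-dimethyltetradeca-2,4,6,8,10,12-hexaenoate
Product: 22 (2E,4E,6E,8E,10E,12Z)-13-[(2S,6S,7aR)-6-hydroxy-4,4,7a-trimethyl-2,4,5,6,7,7a-hexahydro-1-benzofuran-2-yl]-4,9-dimethyltetradeca-2,4,6,8,10,12-hexaen-1-ol
Conditions: i-Bu2AlH (4 equiv), CH2Cl2, −78 °C; aq KNaC4H4O6
Reagents that add atoms: none
Why: 1,2-Reduction of the conjugated ester by the aluminium hydride gives the allylic alcohol without touching any stereocentre or double bond, and the acid-free tartrate work-up protects the doubly allylic C8 ether from epimerisation.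

## Compound list

1 | 4-bromo-3,5-dimethylphenol | Cc1cc(O)cc(C)c1Br | starting material
2 | 2-bromo-N-methoxy-N-methylacetamide | CON(C)C(=O)CBr | starting material
3 | bromo[2-(methoxy(methyl)amino)-2-oxoethyl]zinc (zinc enolate) | CON(C)C(=O)C[Zn]Br | intermediate
4 | 2-(4-hydroxy-2,6-dimethylphenyl)-N-methoxy-N-methylacetamide | Cc1cc(O)cc(C)c1CC(=O)N(C)OC | intermediate
5 | 1-(4-hydroxy-2,6-dimethylphenyl)-4-(trimethylsilyl)but-3-yn-2-one | Cc1cc(O)cc(C)c1CC(=O)C#C[Si](C)(C)C | intermediate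
6 | 4-[(2S)-2-hydroxy-4-(trimethylsilyl)but-3-yn-1-yl]-3,5-dimethylphenol | Cc1cc(O)cc(C)c1C[C@H](O)C#C[Si](C)(C)C | intermediate
7 | 4-[(2S)-2-hydroxybut-3-yn-1-yl]-3,5-dimethylphenol | Cc1cc(O)cc(C)c1C[C@H](O)C#C | intermediate
8 | chelated (Z)-alkenylmagnesium alkoxide of 7 carrying the new C9 methyl (2,5-dihydro-1,2-oxamagnesole; phenol as bromomagnesium phenoxide) | Cc1cc(O[Mg]Br)cc(C)c1C[C@@H]1O[Mg]C=C1C | intermediate
9 | 4-[(2S,3Z)-4-[benzyl(dimethyl)silyl]-2-hydroxy-3-methylbut-3-en-1-yl]-3,5-dimethylphenol | Cc1cc(O)cc(C)c1C[C@H](O)/C(C)=C\[Si](C)(C)Cc1ccccc1 | intermediate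
10 | 4-[(2S,3Z)-4-[benzyl(dimethyl)silyl]-2-hydroxy-3-methylbut-3-en-1-yl]-4-hydroxy-3,5-dimethylcyclohexa-2,5-dien-1-one | CC1=CC(=O)C=C(C)C1(O)C[C@H](O)/C(C)=C\[Si](C)(C)Cc1ccccc1 | intermediate
11 | (2S,3aR,7aR)-2-[(1Z)-1-[benzyl(dimethyl)silyl]prop-1-en-2-yl]-3a-hydroxy-4,7a-dimethyl-3,3a,7,7a-tetrahydro-1-benzofuran-6(2H)-one | C[C@@]12CC(=O)C=C(C)[C@]1(O)C[C@@H](/C(C)=C\[Si](C)(C)Cc1ccccc1)O2 | intermediate
12 | (2S,3aR,7aR)-2-[(1Z)-1-[benzyl(dimethyl)silyl]prop-1-en-2-yl]-3a-hydroxy-4,4,7a-trimethylhexahydro-1-benzofuran-6(2H)-one | C[C@@]12CC(=O)CC(C)(C)[C@]1(O)C[C@@H](/C(C)=C\[Si](C)(C)Cc1ccccc1)O2 | intermediate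
13 | (2S,7aR)-2-[(1Z)-1-[benzyl(dimethyl)silyl]prop-1-en-2-yl]-4,4,7a-trimethyl-2,4,5,7a-tetrahydro-1-benzofuran-6(7H)-one | C[C@@]12CC(=O)CC(C)(C)C1=C[C@@H](/C(C)=C\[Si](C)(C)Cc1ccccc1)O2 | intermediate
14 | (2S,6S,7aR)-2-[(1Z)-1-[benzyl(dimethyl)silyl]prop-1-en-2-yl]-4,4,7a-trimethyl-2,4,5,6,7,7a-hexahydro-1-benzofuran-6-ol | C[C@@]12C[C@@H](O)CC(C)(C)C1=C[C@@H](/C(C)=C\[Si](C)(C)Cc1ccccc1)O2 | intermediate
15 | (2E,4E,6E)-2,7-dimethylocta-2,4,6-trienedial | O=C/C(C)=C/C=C/C=C(C)/C=O | starting material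
16 | triethyl phosphonoacetate | CCOC(=O)CP(=O)(OCC)OCC | starting material
17 | ethyl (2E,4E,6E,8E)-4,9-dimethyl-10-oxodeca-2,4,6,8-tetraenoate | CCOC(=O)/C=C/C(C)=C/C=C/C=C(C)/C=O | intermediate
18 | iodoform (triiodomethane) | IC(I)I | starting material
19 | ethyl (2E,4E,6E,8E,10E)-11-iodo-4,9-dimethylundeca-2,4,6,8,10-pentaenoate | CCOC(=O)/C=C/C(C)=C/C=C/C=C(C)/C=C/I | intermediate
20 | (2S,6S,7aR)-2-[(1Z)-1-[hydroxy(dimethyl)silyl]prop-1-en-2-yl]-4,4,7a-trimethyl-2,4,5,6,7,7a-hexahydro-1-benzofuran-6-ol | C[C@@]12C[C@@H](O)CC(C)(C)C1=C[C@@H](/C(C)=C\[Si](C)(C)O)O2 | intermediate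
21 | ethyl (2E,4E,6E,8E,10E,12Z)-13-[(2S,6S,7aR)-6-hydroxy-4,4,7a-trimethyl-2,4,5,6,7,7a-hexahydro-1-benzofuran-2-yl]-4,9-dimethyltetradeca-2,4,6,8,10,12-hexaenoate | C/C(=C/C=C/C(C)=C/C=C/C=C(C)/C=C/C(=O)OCC)[C@@H]1C=C2C(C)(C)C[C@H](O)C[C@@]2(C)O1 | intermediate
22 | (2E,4E,6E,8E,10E,12Z)-13-[(2S,6S,7aR)-6-hydroxy-4,4,7a-trimethyl-2,4,5,6,7,7a-hexahydro-1-benzofuran-2-yl]-4,9-dimethyltetradeca-2,4,6,8,10,12-hexaen-1-ol | C/C(=C/C=C/C(C)=C/C=C/C=C(C)/C=C/CO)[C@@H]1C=C2C(C)(C)C[C@H](O)C[C@@]2(C)O1 | target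

## Step count and risks

Total step count: 12. Longest linear sequence: 10 (steps 1–8, 11, 12).

Steps most likely to fail:

Step 5 (oxa-Michael closure onto a methyl-bearing carbon; equilibrium position and diastereomer ratio are untested). The fallback gives up thermodynamic control and sets out from crude quinol 10. Treatment with Me3SiOTf and Et3N in CH2Cl2 at −78 °C lets the silylated C8 oxygen add to the silyl-activated dienone, and the enolate is captured irreversibly as (2S,3aR,7aR)-2-[(1Z)-1-[benzyl(dimethyl)silyl]prop-1-en-2-yl]-4,7a-dimethyl-3a,6-bis(trimethylsilyloxy)-2,3,3a,7a-tetrahydro-1-benzofuran F1. Buffered hydrolysis (citric acid, MeOH, 0 °C) without any base returns to the route at enone 11, which is then carried on under the non-basic conditions of step 6.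

Step 6 (cuprate addition to a β,β-disubstituted enone flanked by a fully substituted carbinol). The fallback sets out from enone 11 and brings in the second methyl as a cyclopropane carbon. Dimethylsulfoxonium methylide (Me3S(O)I, NaH, DMSO, rt) adds its methylene to the convex face to give the 4,5-methano ketone (cyclopropyl ketone of 11) F2. Reductive cleavage of the cyclopropane bond that overlaps the carbonyl π-system (SmI2, HMPA, t-BuOH, THF) turns that methylene into the second C1 methyl and returns to the route at ketone 12.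

Step 11 (fluoride-promoted coupling of a hindered trisubstituted Z-alkenylsilane with a light-sensitive polyenyl iodide). The fallback reverses the roles of the partners and sets out from 14 and 17. Iododesilylation of 14 with N-iodosuccinimide (MeCN, 0 °C) gives, with retention, (2S,6S,7aR)-2-[(1Z)-1-iodoprop-1-en-2-yl]-4,4,7a-trimethyl-2,4,5,6,7,7a-hexahydro-1-benzofuran-6-ol F3. Aldehyde 17 is converted with Bu3SnCHBr2, CrCl2 and LiI (Hodgson stannyl-olefination) into ethyl (2E,4E,6E,8E,10E)-4,9-dimethyl-11-(tributylstannyl)undeca-2,4,6,8,10-pentaenoate F4. Stille coupling of F3 with F4 (Pd2(dba)3, AsPh3, NMP, rt, dark) returns to the route at ester 21.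

Further compounds

F1 | step 5 | (2S,3aR,7aR)-2-[(1Z)-1-[benzyl(dimethyl)silyl]prop-1-en-2-yl]-4,7a-dimethyl-3a,6-bis(trimethylsilyloxy)-2,3,3a,7a-tetrahydro-1-benzofuran | C[C@@]12C=C(O[Si](C)(C)C)C=C(C)[C@]1(O[Si](C)(C)C)C[C@@H](/C(C)=C\[Si](C)(C)Cc1ccccc1)O2
F2 | step 6 | 4,5-methano ketone (cyclopropyl ketone of 11, methylene on the convex face): (2S,3aR,7aR)-2-[(1Z)-1-[benzyl(dimethyl)silyl]prop-1-en-2-yl]-3a-hydroxy-4,7a-dimethyl-4,5-methanohexahydro-1-benzofuran-6(2H)-one | C[C@@]12CC(=O)[C@H]3C[C@@]3(C)[C@]1(O)C[C@@H](/C(C)=C\[Si](C)(C)Cc1ccccc1)O2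
F3 | step 11 | (2S,6S,7aR)-2-[(1Z)-1-iodoprop-1-en-2-yl]-4,4,7a-trimethyl-2,4,5,6,7,7a-hexahydro-1-benzofuran-6-ol | C[C@@]12C[C@@H](O)CC(C)(C)C1=C[C@@H](/C(C)=C\I)O2
F4 | step 11 | ethyl (2E,4E,6E,8E,10E)-4,9-dimethyl-11-(tributylstannyl)undeca-2,4,6,8,10-pentaenoate | CCCC[Sn](CCCC)(CCCC)/C=C/C(C)=C/C=C/C=C(C)/C=C/C(=O)OCC
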